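**Retrosynthetic overview**

1. 16 ⇒ pentaol 15: the 2,2-dimethyl-dihydropyran ring is closed last, by protonation of the C3' prenyl group and capture of the tertiary cation by the 4'-OH.
2. 15 ⇒ 14 ⇒ 12: both B-ring C-prenyl groups come from O-allyl ethers by sigmatropic shifts (tert-prenyl ether → C3'; prenyl ether → C2' by para-Claisen–Cope). These ethers also protect the B-ring phenols up to that point.
3. 12 ⇒ chalcone 11 ⇒ ketone 6 + aldehyde 10: the pyranone ring is made by oxidative cyclisation of the 2'-hydroxychalcone, after an aldol C–C bond formation.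
4. 6 ⇒ phloroacetophenone 1 (O-prenylation, Claisen on the symmetric ether, bis-MOM); 10 ⇒ protocatechualdehyde 7 (two O-alkylations).
5. Ring order: A and B rings are bought; pyranone C ring in step 6; dihydropyran ring in step 8.

Assumptions: 16 has no stereocentre and no stereogenic double bond, so the constitution alone defines it (the only stereo-element on the route, the E alkene of 11, is consumed); carbonate 8 is bought as a catalogue reagent.

**Route**

Step 1
Reactants: 1 2',4',6'-trihydroxyacetophenone; 2 prenyl bromide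
Product: 3 1-[2,6-dihydroxy-4-(3-methylbut-2-en-1-yloxy)phenyl]ethan-1-one
Conditions: K2CO3 (1.0 equiv), 2 (1.0 equiv), acetone, 50 °C
Reagents that add atoms: prenyl bromide 2, CC(C)=CCBr
Why: Williamson ether synthesis in which the 4-OH, the most acidic phenol and the only one not hydrogen-bonded to the ketone, is alkylated selectively by one equivalent of bromide, so the product keeps a mirror plane.

Step 2
Reactants: 3 1-[2,6-dihydroxy-4-(3-methylbut-2-en-1-yloxy)phenyl]ethan-1-one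
Product: 4 1-[2,4,6-trihydroxy-3-(2-methylbut-3-en-2-yl)phenyl]ethan-1-one
Conditions: PhNEt2, 190 °C (microwave, sealed, Ar), 45 min
Reagents that add atoms: none
Why: Aromatic Claisen rearrangement ([3,3]) in which C3 and C5 of 3 are equivalent by symmetry, so only one product can form and the allyl unit arrives inverted as the 1,1-dimethylallyl group, while the short heating time limits the abnormal Claisen pathway of the product.

Step 3
Reactants: 4 1-[2,4,6-trihydroxy-3-(2-methylbut-3-en-2-yl)phenyl]ethan-1-one; 5 chloromethyl methyl ether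
Product: 6 1-[2-hydroxy-4,6-bis(methoxymethoxy)-3-(2-methylbut-3-en-2-yl)phenyl]ethan-1-one
Conditions: MOMCl (2.2 equiv), i-Pr2NEt, CH2Cl2, 0 °C → rt
Reagents that add atoms: chloromethyl methyl ether 5, COCCl
Why: MOM ether formation in which the 4-OH and 6-OH react while the 2-OH, wedged between the tert-alkyl group and the acetyl group and chelated to the carbonyl, stays free, and this is the hydroxyl that must close the pyranone so that the dimethylallyl group ends up at C8.

Step 4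
Reactants: 7 3,4-dihydroxybenzaldehyde; 8 tert-butyl 2-methylbut-3-en-2-yl carbonate
Product: 9 3-hydroxy-4-(2-methylbut-3-en-2-yloxy)benzaldehyde
Conditions: Pd(PPh3)4 (3 mol%), 8 (1.05 equiv), THF, 0 °C → rt
Reagents that add atoms: tert-butyl 2-methylbut-3-en-2-yl carbonate 8, C=CC(C)(C)OC(=O)OC(C)(C)C
Why: Pd-catalysed decarboxylative allylic etherification (Tsuji–Trost type) in which the tert-butoxide released from 8 deprotonates the more acidic 4-OH (para to the aldehyde) and this phenoxide attacks the π-allyl complex at its more substituted end under kinetic control, giving the tertiary allyl ether.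

Step 5
Reactants: 9 3-hydroxy-4-(2-methylbut-3-en-2-yloxy)benzaldehyde; 2 prenyl bromide
Product: 10 4-(2-methylbut-3-en-2-yloxy)-3-(3-methylbut-2-en-1-yloxy)benzaldehyde
Conditions: K2CO3, DMF, rt
Reagents that add atoms: prenyl bromide 2, CC(C)=CCBr
Why: Williamson ether synthesis on the remaining phenol at room temperature, far below the temperature at which the tertiary allyl ether rearranges.

Step 6
Reactants: 6 1-[2-hydroxy-4,6-bis(methoxymethoxy)-3-(2-methylbut-3-en-2-yl)phenyl]ethan-1-one; 10 4-(2-methylbut-3-en-2-yloxy)-3-(3-methylbut-2-en-1-yloxy)benzaldehyde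
Product: 12 3-hydroxy-5,7-bis(methoxymethoxy)-8-(2-methylbut-3-en-2-yl)-2-[4-(2-methylbut-3-en-2-yloxy)-3-(3-methylbut-2-en-1-yloxy)phenyl]-4H-chromen-4-one, via chalcone 11 (not isolated)
Conditions: KOH, EtOH–H2O, rt, 48 h; then 30% H2O2, MeOH, 0 °C → rt
Reagents that add atoms: hydrogen peroxide, OO
Why: Claisen–Schmidt aldol condensation gives the E-chalcone 11 and alkaline peroxide then effects the Algar–Flynn–Oyamada oxidative cyclisation (the laboratory counterpart of chalcone isomerase, flavanone 3-hydroxylase and flavonol synthase), in which only the enone is attacked by HOO−, the 2'-phenoxide next to the dimethylallyl group closes the pyranone at the benzylic carbon (helped by the para-alkoxy, ortho-unsubstituted B ring), and the allyl and MOM ethers are inert to base.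

Step 7
Reactants: 12 3-hydroxy-5,7-bis(methoxymethoxy)-8-(2-methylbut-3-en-2-yl)-2-[4-(2-methylbut-3-en-2-yloxy)-3-(3-methylbut-2-en-1-yloxy)phenyl]-4H-chromen-4-one
Product: 14 2-[4,5-dihydroxy-2,3-bis(3-methylbut-2-en-1-yl)phenyl]-3-hydroxy-5,7-bis(methoxymethoxy)-8-(2-methylbut-3-en-2-yl)-4H-chromen-4-one, via mono-rearranged phenol 13 (not isolated)
Conditions: degassed 1,2-Cl2C6H4, 120 °C, 1 h; then 185 °C, 3 h (sealed tube, Ar)
Reagents that add atoms: none
Why: Sigmatropic cascade in which the tertiary allyl ether first undergoes an aromatic Claisen rearrangement to its only free ortho carbon (C3', normal prenyl, phenol 13) and the prenyl ether then undergoes a para-Claisen–Cope rearrangement, the crowded ortho dienone (not enolised in the neutral, non-basic solvent) passing the allyl unit on by a Cope shift to the para carbon C2' as a normal prenyl group, while the MOM ethers and the C8 side chain (no free ortho OH) are stable to heat.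

Step 8
Reactants: 14 2-[4,5-dihydroxy-2,3-bis(3-methylbut-2-en-1-yl)phenyl]-3-hydroxy-5,7-bis(methoxymethoxy)-8-(2-methylbut-3-en-2-yl)-4H-chromen-4-one
Product: 16 broussoflavonol E, via pentaol 15 (not isolated)
Conditions: 3 M aq HCl–MeOH (1:5), 40 °C; evaporate; then Amberlyst-15 (H+ form, dry), PhMe–EtOAc, 40 °C
Reagents that add atoms: none
Why: Acid-catalysed acetal cleavage (MeOH as trap) frees pentaol 15 and the aprotic acid stage then performs the biomimetic Markovnikov hydroalkoxylation, in which protonation of the C3' prenyl group gives a tertiary cation captured by the adjacent 4'-OH as the six-membered 2,2-dimethylchromane, while the C2' prenyl group has no phenol within reach and is only protonated reversibly without a nucleophilic solvent, the vinyl group at C8 would need a secondary cation, and no stereocentre is formed.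

**Compound list**

1 | 2',4',6'-trihydroxyacetophenone | CC(=O)c1c(O)cc(O)cc1O | starting material
2 | prenyl bromide (1-bromo-3-methylbut-2-ene) | CC(C)=CCBr | starting material
3 | 1-[2,6-dihydroxy-4-(3-methylbut-2-en-1-yloxy)phenyl]ethan-1-one | CC(=O)c1c(O)cc(OCC=C(C)C)cc1O | intermediate
4 | 1-[2,4,6-trihydroxy-3-(2-methylbut-3-en-2-yl)phenyl]ethan-1-one | CC(=O)c1c(O)cc(O)c(C(C)(C)C=C)c1O | intermediate
5 | chloromethyl methyl ether (MOMCl) | COCCl | starting material
6 | 1-[2-hydroxy-4,6-bis(methoxymethoxy)-3-(2-methylbut-3-en-2-yl)phenyl]ethan-1-one | CC(=O)c1c(OCOC)cc(OCOC)c(C(C)(C)C=C)c1O | intermediate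
7 | 3,4-dihydroxybenzaldehyde | O=Cc1ccc(O)c(O)c1 | starting material
8 | tert-butyl 2-methylbut-3-en-2-yl carbonate | C=CC(C)(C)OC(=O)OC(C)(C)C | starting material
9 | 3-hydroxy-4-(2-methylbut-3-en-2-yloxy)benzaldehyde | O=Cc1ccc(OC(C)(C)C=C)c(O)c1 | intermediate
10 | 4-(2-methylbut-3-en-2-yloxy)-3-(3-methylbut-2-en-1-yloxy)benzaldehyde | O=Cc1ccc(OC(C)(C)C=C)c(OCC=C(C)C)c1 | intermediate
11 | (E)-1-[2-hydroxy-4,6-bis(methoxymethoxy)-3-(2-methylbut-3-en-2-yl)phenyl]-3-[4-(2-methylbut-3-en-2-yloxy)-3-(3-methylbut-2-en-1-yloxy)phenyl]prop-2-en-1-one | O=C(/C=C/c1ccc(OC(C)(C)C=C)c(OCC=C(C)C)c1)c1c(OCOC)cc(OCOC)c(C(C)(C)C=C)c1O | intermediate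
12 | 3-hydroxy-5,7-bis(methoxymethoxy)-8-(2-methylbut-3-en-2-yl)-2-[4-(2-methylbut-3-en-2-yloxy)-3-(3-methylbut-2-en-1-yloxy)phenyl]-4H-chromen-4-one | C=CC(C)(C)c1c(OCOC)cc(OCOC)c2c(=O)c(O)c(-c3ccc(OC(C)(C)C=C)c(OCC=C(C)C)c3)oc12 | intermediate
13 | 3-hydroxy-2-[4-hydroxy-3-(3-methylbut-2-en-1-yl)-5-(3-methylbut-2-en-1-yloxy)phenyl]-5,7-bis(methoxymethoxy)-8-(2-methylbut-3-en-2-yl)-4H-chromen-4-one | C=CC(C)(C)c1c(OCOC)cc(OCOC)c2c(=O)c(O)c(-c3cc(CC=C(C)C)c(O)c(OCC=C(C)C)c3)oc12 | intermediate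
14 | 2-[4,5-dihydroxy-2,3-bis(3-methylbut-2-en-1-yl)phenyl]-3-hydroxy-5,7-bis(methoxymethoxy)-8-(2-methylbut-3-en-2-yl)-4H-chromen-4-one | C=CC(C)(C)c1c(OCOC)cc(OCOC)c2c(=O)c(O)c(-c3cc(O)c(O)c(CC=C(C)C)c3CC=C(C)C)oc12 | intermediate
15 | 2-[4,5-dihydroxy-2,3-bis(3-methylbut-2-en-1-yl)phenyl]-3,5,7-trihydroxy-8-(2-methylbut-3-en-2-yl)-4H-chromen-4-one | C=CC(C)(C)c1c(O)cc(O)c2c(=O)c(O)c(-c3cc(O)c(O)c(CC=C(C)C)c3CC=C(C)C)oc12 | intermediate
16 | broussoflavonol E, 3,5,7-trihydroxy-2-[8-hydroxy-2,2-dimethyl-5-(3-methylbut-2-en-1-yl)-3,4-dihydro-2H-chromen-6-yl]-8-(2-methylbut-3-en-2-yl)-4H-chromen-4-one | C=CC(C)(C)c1c(O)cc(O)c2c(=O)c(O)c(-c3cc(O)c4c(c3CC=C(C)C)CCC(C)(C)O4)oc12 | target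

**Step count and risks**

Total steps: 8. Longest linear sequence: 6 steps (1 → 3 → 4 → 6 → 12 → 14 → 16).

Most likely to fail, step 7: the prenyl ether of 13 may stop at the ortho carbon C6' as a 1,1-dimethylallyl group, or lose isoprene, instead of reaching C2'. The fallback puts the C2' prenyl group in by cross-coupling on the aldehyde and sets out from 9. Heating 9 in toluene at 110 °C gives 3,4-dihydroxy-5-(3-methylbut-2-en-1-yl)benzaldehyde F1, and Amberlyst-15 in the same flask closes it to 8-hydroxy-2,2-dimethyl-3,4-dihydro-2H-chromene-6-carbaldehyde F2 (the prenyl group is then the only alkene, so the ring closure is unambiguous). MOMCl and i-Pr2NEt give 8-(methoxymethoxy)-2,2-dimethyl-3,4-dihydro-2H-chromene-6-carbaldehyde F3. NBS in MeCN brominates para to the MOM ether (the veratraldehyde pattern) to give 5-bromo-8-(methoxymethoxy)-2,2-dimethyl-3,4-dihydro-2H-chromene-6-carbaldehyde F4. Stille coupling with tributyl(3-methylbut-2-en-1-yl)stannane (Pd(PPh3)4, DMF, 90 °C) gives 8-(methoxymethoxy)-2,2-dimethyl-5-(3-methylbut-2-en-1-yl)-3,4-dihydro-2H-chromene-6-carbaldehyde F5. Condensation of F5 with 6 (KOH, EtOH) gives (E)-1-[2-hydroxy-4,6-bis(methoxymethoxy)-3-(2-methylbut-3-en-2-yl)phenyl]-3-[8-(methoxymethoxy)-2,2-dimethyl-5-(3-methylbut-2-en-1-yl)-3,4-dihydro-2H-chromen-6-yl]prop-2-en-1-one F6, and alkaline H2O2 converts it into 3-hydroxy-5,7-bis(methoxymethoxy)-2-[8-(methoxymethoxy)-2,2-dimethyl-5-(3-methylbut-2-en-1-yl)-3,4-dihydro-2H-chromen-6-yl]-8-(2-methylbut-3-en-2-yl)-4H-chromen-4-one F7. 3 M HCl in MeOH at 40 °C removes the three MOM groups and the fallback comes back to the route at 16.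

Second, step 8: the acid stage may hydrate or isomerise the C2' prenyl group, or close the 8-(1,1-dimethylallyl)/7-OH pair to a dihydrofuran. The fallback closes the ring with a selenium electrophile instead of a proton, before the MOM groups come off, and sets out from 14. N-(Phenylseleno)phthalimide with catalytic PPTS in CH2Cl2 at 0 °C forms seleniranium ions reversibly on the two alkenes that have no phenol in reach, so only the C3' prenyl group is trapped (6-endo, Markovnikov) as racemic 3-hydroxy-2-[8-hydroxy-2,2-dimethyl-5-(3-methylbut-2-en-1-yl)-3-(phenylselanyl)-3,4-dihydro-2H-chromen-6-yl]-5,7-bis(methoxymethoxy)-8-(2-methylbut-3-en-2-yl)-4H-chromen-4-one F8. Bu3SnH and AIBN in toluene at 80 °C remove the selenium to give 3-hydroxy-2-[8-hydroxy-2,2-dimethyl-5-(3-methylbut-2-en-1-yl)-3,4-dihydro-2H-chromen-6-yl]-5,7-bis(methoxymethoxy)-8-(2-methylbut-3-en-2-yl)-4H-chromen-4-one F9. 3 M HCl in MeOH at 40 °C then cleaves the two MOM ethers and the fallback comes back to the route at 16.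

Third, step 6: the peroxide stage may give the aurone (5-exo opening of the chalcone epoxide, the known bias of 6'-alkoxy chalcones), and the aldol of the hindered ketone may be slow. The fallback closes the pyranone ring first and adds the oxygen afterwards, following the biosynthetic order; it sets out from chalcone 11, isolated by working up step 6 before the peroxide is added. NaOAc in EtOH at 60 °C closes 11 by oxa-Michael addition to racemic 5,7-bis(methoxymethoxy)-8-(2-methylbut-3-en-2-yl)-2-[4-(2-methylbut-3-en-2-yloxy)-3-(3-methylbut-2-en-1-yloxy)phenyl]-2,3-dihydro-4H-chromen-4-one F10. LiHMDS in THF at −78 °C followed by 2-(phenylsulfonyl)-3-phenyloxaziridine hydroxylates the enolate trans to the aryl group to give rac-(2R,3R)-3-hydroxy-5,7-bis(methoxymethoxy)-8-(2-methylbut-3-en-2-yl)-2-[4-(2-methylbut-3-en-2-yloxy)-3-(3-methylbut-2-en-1-yloxy)phenyl]-2,3-dihydro-4H-chromen-4-one F11 (the low temperature holds back ring-opening of the enolate). NaOH and H2O2 in MeOH dehydrogenate F11 and the fallback comes back to the route at 12.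

**Further compounds**

F1 | step 7 | 3,4-dihydroxy-5-(3-methylbut-2-en-1-yl)benzaldehyde | O=Cc1cc(O)c(O)c(CC=C(C)C)c1
F2 | step 7 | 8-hydroxy-2,2-dimethyl-3,4-dihydro-2H-chromene-6-carbaldehyde | O=Cc1cc(O)c2OC(C)(C)CCc2c1
F3 | step 7 | 8-(methoxymethoxy)-2,2-dimethyl-3,4-dihydro-2H-chromene-6-carbaldehyde | O=Cc1cc(OCOC)c2OC(C)(C)CCc2c1
F4 | step 7 | 5-bromo-8-(methoxymethoxy)-2,2-dimethyl-3,4-dihydro-2H-chromene-6-carbaldehyde | O=Cc1cc(OCOC)c2OC(C)(C)CCc2c1Br
F5 | step 7 | 8-(methoxymethoxy)-2,2-dimethyl-5-(3-methylbut-2-en-1-yl)-3,4-dihydro-2H-chromene-6-carbaldehyde | O=Cc1cc(OCOC)c2OC(C)(C)CCc2c1CC=C(C)C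
F6 | step 7 | (E)-1-[2-hydroxy-4,6-bis(methoxymethoxy)-3-(2-methylbut-3-en-2-yl)phenyl]-3-[8-(methoxymethoxy)-2,2-dimethyl-5-(3-methylbut-2-en-1-yl)-3,4-dihydro-2H-chromen-6-yl]prop-2-en-1-one | O=C(/C=C/c1cc(OCOC)c2OC(C)(C)CCc2c1CC=C(C)C)c1c(OCOC)cc(OCOC)c(C(C)(C)C=C)c1O
F7 | step 7 | 3-hydroxy-5,7-bis(methoxymethoxy)-2-[8-(methoxymethoxy)-2,2-dimethyl-5-(3-methylbut-2-en-1-yl)-3,4-dihydro-2H-chromen-6-yl]-8-(2-methylbut-3-en-2-yl)-4H-chromen-4-one | C=CC(C)(C)c1c(OCOC)cc(OCOC)c2c(=O)c(O)c(-c3cc(OCOC)c4c(c3CC=C(C)C)CCC(C)(C)O4)oc12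
F8 | step 8 | racemic 3-hydroxy-2-[8-hydroxy-2,2-dimethyl-5-(3-methylbut-2-en-1-yl)-3-(phenylselanyl)-3,4-dihydro-2H-chromen-6-yl]-5,7-bis(methoxymethoxy)-8-(2-methylbut-3-en-2-yl)-4H-chromen-4-one | C=CC(C)(C)c1c(OCOC)cc(OCOC)c2c(=O)c(O)c(-c3cc(O)c4c(c3CC=C(C)C)CC([Se]c3ccccc3)C(C)(C)O4)oc12
F9 | step 8 | 3-hydroxy-2-[8-hydroxy-2,2-dimethyl-5-(3-methylbut-2-en-1-yl)-3,4-dihydro-2H-chromen-6-yl]-5,7-bis(methoxymethoxy)-8-(2-methylbut-3-en-2-yl)-4H-chromen-4-one | C=CC(C)(C)c1c(OCOC)cc(OCOC)c2c(=O)c(O)c(-c3cc(O)c4c(c3CC=C(C)C)CCC(C)(C)O4)oc12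
F10 | step 6 | racemic 5,7-bis(methoxymethoxy)-8-(2-methylbut-3-en-2-yl)-2-[4-(2-methylbut-3-en-2-yloxy)-3-(3-methylbut-2-en-1-yloxy)phenyl]-2,3-dihydro-4H-chromen-4-one | C=CC(C)(C)c1c(OCOC)cc(OCOC)c2c1OC(CC2=O)c1ccc(OC(C)(C)C=C)c(OCC=C(C)C)c1
F11 | step 6 | rac-(2R,3R)-3-hydroxy-5,7-bis(methoxymethoxy)-8-(2-methylbut-3-en-2-yl)-2-[4-(2-methylbut-3-en-2-yloxy)-3-(3-methylbut-2-en-1-yloxy)phenyl]-2,3-dihydro-4H-chromen-4-one (racemate, one enantiomer drawn) | C=CC(C)(C)c1c(OCOC)cc(OCOC)c2c1O[C@H](c1ccc(OC(C)(C)C=C)c(OCC=C(C)C)c1)[C@@H](O)C2=O
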